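**Retrosynthetic overview**

1. The enone is cut at the C7–C(=O) bond: a C7 carbanion of the dihydrobenzofuran (directed lithiation between the methoxy oxygen and O1) and an (E)-cinnamoyl Weinreb amide made by Horner–Wadsworth–Emmons olefination.
2. The dihydrofuran ring is cut at C3–C3a: an aryllithium at C3a opens the CH2–O bond of a 3-aryloxy-2,2-dimethyloxetane, so the C–C bond and the tertiary alcohol appear in the same event.
3. Enabling feature: the carbinol oxygen is 1,3 to C3 (C3–C2–C(CH3)2–O), so C3, C2, the carbinol carbon and its oxygen can be held as an oxetane ring with C2 already bonded to O1. C3a lies between O1 and the C4 oxygen of the resorcinol ring, so mirror-symmetric 2-iodo-5-methoxyresorcinol carries the halogen exactly there.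
4. The oxetane comes from Williamson closure of a 1,3-bromohydrin, itself made by SN2 opening (inversion, sets C2) of silyl-protected (S)-3,3-dimethylglycidol (Sharpless epoxidation of prenol) by the iodoresorcinol.
5. Ring order: both benzene rings are bought; oxirane (step 1, opened in step 4), temporary oxetane (step 6), dihydrofuran (step 7).

Key step: step 7

Remark: locants are those of the 2,3-dihydro-1-benzofuran core of the target (O1, C2, C3, C3a, C4 to C7, C7a) and are also used for the atoms of earlier intermediates that become these positions.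

**Route**

Step 1
Reactants: 1 3-methylbut-2-en-1-ol (prenol)
Product: 2 [(2S)-3,3-dimethyloxiran-2-yl]methanol
Conditions: Ti(OiPr)4 (cat.), L-(+)-diisopropyl tartrate (cat.), t-BuOOH, 4 Å molecular sieves, CH2Cl2, −20 °C
Reagents that add atoms: tert-butyl hydroperoxide, CC(C)(C)OO
Why: Sharpless asymmetric epoxidation of a primary allylic alcohol; by the usual facial rule of this reaction the L-(+)-tartrate catalyst should deliver oxygen to the face that makes C2 (S), and this is the only stereocenter the route has to set.

Step 2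
Reactants: 2 [(2S)-3,3-dimethyloxiran-2-yl]methanol
Product: 3 tert-butyl{[(2S)-3,3-dimethyloxiran-2-yl]methoxy}diphenylsilane
Conditions: TBDPSCl, imidazole, CH2Cl2, 0 °C → rt
Reagents that add atoms: tert-butyl(chloro)diphenylsilane, CC(C)(C)[Si](Cl)(c1ccccc1)c1ccccc1
Why: Standard silylation of a primary alcohol; the base-stable silyl ether blocks the Payne rearrangement that a free epoxy alcohol could undergo in step 4.

Step 3
Reactants: 4 5-methoxybenzene-1,3-diol
Product: 5 2-iodo-5-methoxybenzene-1,3-diol
Conditions: I2 (1.05 equiv), NaHCO3, H2O/THF, 0 °C → rt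
Reagents that add atoms: iodine, II
Why: Electrophilic aromatic iodination of the phenoxide, expected at the carbon between the two hydroxyl groups as with resorcinol itself; the product keeps the mirror plane, so its two hydroxyl groups are equivalent and the halogen marks the future C3a.

Step 4
Reactants: 5 2-iodo-5-methoxybenzene-1,3-diol; 3 tert-butyl{[(2S)-3,3-dimethyloxiran-2-yl]methoxy}diphenylsilane
Product: 7 (2R)-2-(3-hydroxy-2-iodo-5-methoxyphenoxy)-3-methylbutane-1,3-diol, via silyl ether 6 (not isolated)
Conditions: 5 (2.5 equiv), Cs2CO3 (0.5 equiv), DMF, 100 °C; then TBAF, THF, rt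
Reagents that add atoms: none
Why: Base-mediated SN2 opening of the trisubstituted epoxide by the phenoxide at its CH carbon with inversion (S in 3 becomes R at the future C2), followed by fluoride desilylation; the excess of the symmetric diol should hold back double alkylation.

Step 5
Reactants: 7 (2R)-2-(3-hydroxy-2-iodo-5-methoxyphenoxy)-3-methylbutane-1,3-diol
Product: 8 3-{[(2S)-1-bromo-3-hydroxy-3-methylbutan-2-yl]oxy}-2-iodo-5-methoxyphenol
Conditions: CBr4, PPh3, THF, 0 °C → rt
Reagents that add atoms: tetrabromomethane, BrC(Br)(Br)Br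
Why: Appel bromination, selective for the primary alcohol over the tertiary alcohol and the phenol; the spatial arrangement at C2 is unchanged (the descriptor becomes S only because CH2Br now outranks the carbinol carbon).

Step 6
Reactants: 8 3-{[(2S)-1-bromo-3-hydroxy-3-methylbutan-2-yl]oxy}-2-iodo-5-methoxyphenol
Product: 9 3-{[(3R)-2,2-dimethyloxetan-3-yl]oxy}-2-iodo-5-methoxyphenol
Conditions: NaH (2.5 equiv), THF, 0 °C → 45 °C
Reagents that add atoms: none
Why: Intramolecular Williamson etherification, a 4-exo-tet closure of the tertiary alkoxide onto the primary bromide that the gem-dimethyl group favours; no bond to the stereocenter is broken.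

Step 7
Reactants: 9 3-{[(3R)-2,2-dimethyloxetan-3-yl]oxy}-2-iodo-5-methoxyphenol
Product: 11 (2R)-2-(2-hydroxypropan-2-yl)-6-methoxy-2,3-dihydro-1-benzofuran-4-ol, via dilithio aryl species 10 (not isolated)
Conditions: t-BuLi (3.2 equiv), THF/Et2O, −78 °C → rt; H2O
Reagents that add atoms: none
Why: Proposed new method: the first equivalent of t-BuLi forms the lithium phenoxide and iodine–lithium exchange at C3a, the carbon between the two ring oxygens, gives aryllithium 10, whose carbanion then attacks the oxetane CH2 in an intramolecular SN2 reaction that breaks the CH2–O bond, releases the strain of the four-membered ring (about 105 kJ/mol) and leaves the tertiary lithium alkoxide, so that the C3–C3a bond, the dihydrofuran ring and the free carbinol arise together. The closest known reaction types are the Parham cyclisation of aryllithiums onto tethered epoxides or alkyl halides and the intermolecular opening of oxetanes by organolithium reagents. The dihydrofuran ring closes in the 5-exo-tet mode, with the breaking C–O bond outside the new ring. No new stereocenter is formed, and C2 keeps its (R) configuration because none of its bonds is broken. The step needs attack at the CH2 carbon and not at the quaternary oxetane carbon, which the SN2 preference of a carbanion for a primary centre secures as long as no Lewis acid is present to ionise the tertiary C–O bond, and it needs one defined site of metalation, which the position of the iodine fixes. The phenol is carried as its lithium salt because a silyl ether next to the carbanion would migrate from oxygen to carbon.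

Step 8
Reactants: 11 (2R)-2-(2-hydroxypropan-2-yl)-6-methoxy-2,3-dihydro-1-benzofuran-4-ol
Product: 12 2-[(2R)-6-methoxy-4-(triisopropylsilyloxy)-2,3-dihydro-1-benzofuran-2-yl]propan-2-ol
Conditions: TIPSCl, imidazole, DMF, rt
Reagents that add atoms: chlorotriisopropylsilane, CC(C)[Si](Cl)(C(C)C)C(C)C
Why: Selective silylation of the phenol (the tertiary alcohol is too hindered to react); the bulky, poorly coordinating silyl ether shields C5 for step 10.

Step 9
Reactants: 13 4-(tert-butyldimethylsilyloxy)benzaldehyde; 14 diethyl {2-[methoxy(methyl)amino]-2-oxoethyl}phosphonate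
Product: 15 (2E)-3-[4-(tert-butyldimethylsilyloxy)phenyl]-N-methoxy-N-methylprop-2-enamide
Conditions: NaH, THF, 0 °C → rt
Reagents that add atoms: none
Why: Horner–Wadsworth–Emmons olefination with a stabilised phosphonate anion, which should give the (E)-alkene.

Step 10
Reactants: 12 2-[(2R)-6-methoxy-4-(triisopropylsilyloxy)-2,3-dihydro-1-benzofuran-2-yl]propan-2-ol; 15 (2E)-3-[4-(tert-butyldimethylsilyloxy)phenyl]-N-methoxy-N-methylprop-2-enamide
Product: 17 (2E)-3-[4-(tert-butyldimethylsilyloxy)phenyl]-1-[(2R)-2-(2-hydroxypropan-2-yl)-6-methoxy-4-(triisopropylsilyloxy)-2,3-dihydro-1-benzofuran-7-yl]prop-2-en-1-one, via C7-lithiated alkoxide 16 (not isolated)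
Conditions: s-BuLi (2.3 equiv), TMEDA, THF, −78 → −30 °C; then 15, −78 → 0 °C; H2O
Reagents that add atoms: none
Why: Directed ortho-lithiation followed by Weinreb ketone synthesis; after the alkoxide has formed, the C7 hydrogen between the methoxy oxygen and O1 should be removed in preference to the C5 hydrogen next to the silyl ether, and the chelated tetrahedral adduct should prevent over-addition.

Step 11
Reactants: 17 (2E)-3-[4-(tert-butyldimethylsilyloxy)phenyl]-1-[(2R)-2-(2-hydroxypropan-2-yl)-6-methoxy-4-(triisopropylsilyloxy)-2,3-dihydro-1-benzofuran-7-yl]prop-2-en-1-one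
Product: 18 (2E)-1-[(2R)-4-hydroxy-2-(2-hydroxypropan-2-yl)-6-methoxy-2,3-dihydro-1-benzofuran-7-yl]-3-(4-hydroxyphenyl)prop-2-en-1-one
Conditions: TBAF (2.5 equiv), AcOH, THF, 0 °C
Reagents that add atoms: none
Why: Fluoride cleavage of the two aryl silyl ethers under acetic acid buffering, mild enough for the enone and the tertiary alcohol.

**Compound list**

1 | 3-methylbut-2-en-1-ol (prenol) | CC(C)=CCO | starting material
2 | [(2S)-3,3-dimethyloxiran-2-yl]methanol | OC[C@@H]1OC1(C)C | intermediate
3 | tert-butyl{[(2S)-3,3-dimethyloxiran-2-yl]methoxy}diphenylsilane | CC(C)(C)[Si](OC[C@@H]1OC1(C)C)(c1ccccc1)c1ccccc1 | intermediate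
4 | 5-methoxybenzene-1,3-diol | COc1cc(O)cc(O)c1 | starting material
5 | 2-iodo-5-methoxybenzene-1,3-diol | COc1cc(O)c(I)c(O)c1 | intermediate
6 | 3-{[(2R)-1-(tert-butyldiphenylsilyloxy)-3-hydroxy-3-methylbutan-2-yl]oxy}-2-iodo-5-methoxyphenol | COc1cc(O)c(I)c(O[C@H](CO[Si](c2ccccc2)(c2ccccc2)C(C)(C)C)C(C)(C)O)c1 | intermediate
7 | (2R)-2-(3-hydroxy-2-iodo-5-methoxyphenoxy)-3-methylbutane-1,3-diol | COc1cc(O)c(I)c(O[C@H](CO)C(C)(C)O)c1 | intermediate
8 | 3-{[(2S)-1-bromo-3-hydroxy-3-methylbutan-2-yl]oxy}-2-iodo-5-methoxyphenol | COc1cc(O)c(I)c(O[C@H](CBr)C(C)(C)O)c1 | intermediate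
9 | 3-{[(3R)-2,2-dimethyloxetan-3-yl]oxy}-2-iodo-5-methoxyphenol | COc1cc(O)c(I)c(O[C@@H]2COC2(C)C)c1 | intermediate
10 | lithium 3-{[(3R)-2,2-dimethyloxetan-3-yl]oxy}-2-lithio-5-methoxyphenolate | COc1cc(O[Li])c([Li])c(O[C@@H]2COC2(C)C)c1 | intermediate
11 | (2R)-2-(2-hydroxypropan-2-yl)-6-methoxy-2,3-dihydro-1-benzofuran-4-ol | COc1cc(O)c2c(c1)O[C@@H](C(C)(C)O)C2 | intermediate
12 | 2-[(2R)-6-methoxy-4-(triisopropylsilyloxy)-2,3-dihydro-1-benzofuran-2-yl]propan-2-ol | COc1cc(O[Si](C(C)C)(C(C)C)C(C)C)c2c(c1)O[C@@H](C(C)(C)O)C2 | intermediate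
13 | 4-(tert-butyldimethylsilyloxy)benzaldehyde | CC(C)(C)[Si](C)(C)Oc1ccc(C=O)cc1 | starting material
14 | diethyl {2-[methoxy(methyl)amino]-2-oxoethyl}phosphonate | CCOP(=O)(CC(=O)N(C)OC)OCC | starting material
15 | (2E)-3-[4-(tert-butyldimethylsilyloxy)phenyl]-N-methoxy-N-methylprop-2-enamide | CON(C)C(=O)/C=C/c1ccc(O[Si](C)(C)C(C)(C)C)cc1 | intermediate
16 | lithium 2-[(2R)-7-lithio-6-methoxy-4-(triisopropylsilyloxy)-2,3-dihydro-1-benzofuran-2-yl]propan-2-olate | COc1cc(O[Si](C(C)C)(C(C)C)C(C)C)c2c(c1[Li])O[C@@H](C(C)(C)O[Li])C2 | intermediate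
17 | (2E)-3-[4-(tert-butyldimethylsilyloxy)phenyl]-1-[(2R)-2-(2-hydroxypropan-2-yl)-6-methoxy-4-(triisopropylsilyloxy)-2,3-dihydro-1-benzofuran-7-yl]prop-2-en-1-one | COc1cc(O[Si](C(C)C)(C(C)C)C(C)C)c2c(c1C(=O)/C=C/c1ccc(O[Si](C)(C)C(C)(C)C)cc1)O[C@@H](C(C)(C)O)C2 | intermediate
18 | (2E)-1-[(2R)-4-hydroxy-2-(2-hydroxypropan-2-yl)-6-methoxy-2,3-dihydro-1-benzofuran-7-yl]-3-(4-hydroxyphenyl)prop-2-en-1-one | COc1cc(O)c2c(c1C(=O)/C=C/c1ccc(O)cc1)O[C@@H](C(C)(C)O)C2 | target

**Step count and risks**

Total step count: 11. Longest linear sequence: 9 steps (steps 1, 2, 4, 5, 6, 7, 8, 10, 11).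

Steps most likely to fail:

Step 7 (proposed new method). The aryllithium may be protonated or decompose on warming before it opens the unactivated oxetane, or ring opening may be slow enough for intermolecular pathways to compete. The fallback is a classical Parham cycloalkylation onto a primary bromide and sets out from 8. Treatment of 8 with MOMCl and i-Pr2NEt (CH2Cl2, 40 °C) should protect the phenol and the tertiary alcohol to give 1-{[(2S)-1-bromo-3-(methoxymethoxy)-3-methylbutan-2-yl]oxy}-2-iodo-5-methoxy-3-(methoxymethoxy)benzene F1. With t-BuLi (2.1 equiv, THF, −78 °C → rt), iodine–lithium exchange and 5-exo-tet displacement of bromide should then give (2R)-6-methoxy-4-(methoxymethoxy)-2-[2-(methoxymethoxy)propan-2-yl]-2,3-dihydro-1-benzofuran F2. HCl in MeOH should remove both acetals, and the fallback comes back to the route at 11.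

Step 10. Deprotonation may occur at C5 instead of C7 (poor site selectivity), metalation beside the alkoxide may be incomplete, or the aryllithium may add in conjugate fashion. The fallback generates the carbanion by halogenation and halogen–metal exchange and sets out from 12. NBS (MeCN, 0 °C) should brominate para to the silyloxy group, at C7, with C5 shielded, to give 2-[(2R)-7-bromo-6-methoxy-4-(triisopropylsilyloxy)-2,3-dihydro-1-benzofuran-2-yl]propan-2-ol F3. n-BuLi (1 equiv) for the alkoxide, then t-BuLi (2 equiv, THF, −78 °C) for bromine–lithium exchange, then 15, should give the ketone, and the fallback comes back at 17.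

Step 3. Iodination may go to the carbon between hydroxyl and methoxy, or twice (poor positional selectivity, over-iodination). The fallback fixes the position by directed ortho-lithiation and sets out from 4. MOMCl and i-Pr2NEt should give 1-methoxy-3,5-bis(methoxymethoxy)benzene F4. n-BuLi (THF, 0 °C) should metalate between the two acetal oxygens, and I2 should then give 2-iodo-5-methoxy-1,3-bis(methoxymethoxy)benzene F5. HCl in MeOH should free both phenols, and the fallback comes back at 5.

Further compounds

F1 | step 7 | 1-{[(2S)-1-bromo-3-(methoxymethoxy)-3-methylbutan-2-yl]oxy}-2-iodo-5-methoxy-3-(methoxymethoxy)benzene | COc1cc(OCOC)c(I)c(O[C@H](CBr)C(C)(C)OCOC)c1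
F2 | step 7 | (2R)-6-methoxy-4-(methoxymethoxy)-2-[2-(methoxymethoxy)propan-2-yl]-2,3-dihydro-1-benzofuran | COc1cc(OCOC)c2c(c1)O[C@@H](C(C)(C)OCOC)C2
F3 | step 10 | 2-[(2R)-7-bromo-6-methoxy-4-(triisopropylsilyloxy)-2,3-dihydro-1-benzofuran-2-yl]propan-2-ol | COc1cc(O[Si](C(C)C)(C(C)C)C(C)C)c2c(c1Br)O[C@@H](C(C)(C)O)C2
F4 | step 3 | 1-methoxy-3,5-bis(methoxymethoxy)benzene | COCOc1cc(OC)cc(OCOC)c1
F5 | step 3 | 2-iodo-5-methoxy-1,3-bis(methoxymethoxy)benzene | COCOc1cc(OC)cc(OCOC)c1I
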